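**Plan**

Locants follow daucane numbering: C1 (ring-fusion carbon with methyl), C2 (O-angelate), C3, C4 (OH, isopropyl), C5 (ring-fusion CH), C6 (O-aroyl), C7, C8 (methyl)=C9, C10.
Retrosynthesis: the two ester C–O bonds (C2 angelate, C6 trimethoxybenzoate) are cut first, then the C4–isopropyl bond, then C1–C5 and C1–C10, which returns the hydroazulene to a benzene ring with an α-diazoethyl ketone side chain; the chain is cut at C1–C2 (acylation of diazoethane) and C3–C4 (acetate aldol).
Enabling feature: the seven-membered ring is a 2-oxy-4-methylphenyl ring (C5 ipso, C6 oxygen, C8 methyl) with one extra carbon, quaternary C1, inserted between C5 and C10; C1 bears a methyl and adjoins oxygenated C2, the pattern a ketone-flanked carbene carbon leaves after a Buchner ring expansion.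
Forward: silylated 4-methylsalicylaldehyde, asymmetric acetate aldol, diazo ketone, then one intramolecular Buchner reaction that closes the five-membered ring (C1–C5) and expands the arene to the seven-membered ring; no ring is formed afterwards.
Stereochemistry: the aldol sets a temporary C4 carbinol that directs the arene face and fixes C1 (then erased by oxidation); C2 by CBS reduction; C4 by organocerium addition anti to the C2 silyloxy group; C5 by thermodynamic ketonisation (cis fusion); C6 by hydroxyl-directed hydride delivery; the Z alkene comes with angelic acid.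

Key step: step 6

Remark (assumption): ketone 20 is assumed to prefer the cis ring fusion thermodynamically (C6 anti to the C4 isopropyl and C1 methyl groups); this is what sets C5.

**Route**

Step 1
Reactants: 1 2-hydroxy-4-methylbenzaldehyde
Product: 2 4-methyl-2-(triisopropylsilyloxy)benzaldehyde
Conditions: i-Pr3SiCl, imidazole, DMF, rt
Reagents that add atoms: triisopropylsilyl chloride, CC(C)[Si](Cl)(C(C)C)C(C)C
Why: Imidazole-promoted silylation of the phenol (silyl ether formation) masks the only acidic OH as a robust aryl triisopropylsilyl ether that later becomes the C6 silyl enol ether and serves as the steric control element of the key step.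

Step 2
Reactants: 2 4-methyl-2-(triisopropylsilyloxy)benzaldehyde; 3 1-(tert-butyldimethylsilyloxy)-1-methoxyethene
Product: 5 methyl (R)-3-hydroxy-3-[4-methyl-2-(triisopropylsilyloxy)phenyl]propanoate, via trichlorosilyl ether 4 (not isolated)
Conditions: SiCl4, chiral bisphosphoramide (two N,N'-dimethyl-1,1'-binaphthyl-2,2'-diamine phosphoramide units joined through an N,N'-dimethylpentane-1,5-diamine chain; the enantiomer that exposes the Re face of the aldehyde; 5 mol %), CH2Cl2, −78 °C; cold sat. aq. NaHCO3
Reagents that add atoms: none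
Why: Lewis-base-catalysed Mukaiyama acetate aldol in which the chiral phosphoramide-bound trichlorosilyl cation activates the aldehyde and shields one face, so that the ketene acetal adds to the Re face and the (R)-carbinol (the temporary C4 centre) is formed, the trichlorosilyl ether being hydrolysed on bicarbonate work-up.

Step 3
Reactants: 5 methyl (R)-3-hydroxy-3-[4-methyl-2-(triisopropylsilyloxy)phenyl]propanoate
Product: 6 methyl (R)-3-[4-methyl-2-(triisopropylsilyloxy)phenyl]-3-(triethylsilyloxy)propanoate
Conditions: Et3SiOTf, 2,6-lutidine, CH2Cl2, −78 → 0 °C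
Reagents that add atoms: triethylsilyl triflate, CC[Si](CC)(CC)OS(=O)(=O)C(F)(F)F
Why: Silyl triflate etherification of the secondary benzylic alcohol under a non-nucleophilic base protects the C4 oxygen for the carbene step as a triethylsilyl ether that is smaller and more labile than the aryl triisopropylsilyl ether.

Step 4
Reactants: 6 methyl (R)-3-[4-methyl-2-(triisopropylsilyloxy)phenyl]-3-(triethylsilyloxy)propanoate
Product: 7 (R)-3-[4-methyl-2-(triisopropylsilyloxy)phenyl]-3-(triethylsilyloxy)propanoic acid
Conditions: Me3SnOH, ClCH2CH2Cl, 70 °C; cold 0.01 M aq. HCl wash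
Reagents that add atoms: trimethyltin hydroxide, C[Sn](C)(C)O
Why: Trimethyltin hydroxide hydrolysis of a methyl ester proceeds under neutral conditions that avoid β-elimination of the silyloxy group and cleavage of the aryl silyl ether.

Step 5
Reactants: 7 (R)-3-[4-methyl-2-(triisopropylsilyloxy)phenyl]-3-(triethylsilyloxy)propanoic acid; 8 N-ethyl-N-nitrosourea
Product: 11 (R)-2-diazo-5-[4-methyl-2-(triisopropylsilyloxy)phenyl]-5-(triethylsilyloxy)pentan-3-one, via mixed anhydride 9 (not isolated), via diazoethane 10 (not isolated)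
Conditions: i-BuOCOCl, Et3N, THF, −20 °C; then excess CH3CHN2 in Et2O (from 8, 40% aq. KOH, Et2O, 0 °C, dried over KOH), −20 → 0 °C
Reagents that add atoms: none
Why: Acylation of a diazoalkane by a mixed carbonic anhydride (the diazo ketone synthesis of the Arndt–Eistert sequence) takes place at the diazo carbon of diazoethane under cold, weakly basic conditions that leave both silyl ethers and the stereocentre untouched.

Step 6
Reactants: 11 (R)-2-diazo-5-[4-methyl-2-(triisopropylsilyloxy)phenyl]-5-(triethylsilyloxy)pentan-3-one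
Product: 13 (1R,4R)-8a-methylazulenone (C2 ketone; C4 OSiEt3; C6 OSi(i-Pr)3 trienol ether; C1 methyl trans to OSiEt3), via norcaradiene 12 (not isolated)
Conditions: Rh2(OAc)4 (1 mol %), CH2Cl2, reflux, slow addition of 11
Reagents that add atoms: none
Why: Rh2(OAc)4 expels N2 from 11 to give a rhodium-bound carbene at C1 that cyclopropanates the C5–C10 bond of the arene, and norcaradiene 12 opens by disrotatory 6π electrocyclic cleavage of the C5–C10 σ bond to cycloheptatriene 13; this is the intramolecular Buchner reaction, the closest known case being the rhodium carboxylate cyclisation of 2-diazo-5-arylpentan-3-ones to 8a-methylazulenones. The five-membered ring closes by C1–C5 bond formation as the C2–C3–C4 tether folds the carbene onto the ipso carbon (5-exo attack on the aromatic π bond), and the seven-membered ring arises by expansion of the benzene ring, C1 being inserted between C5 and C10. The new quaternary centre C1 is controlled by the C4 stereocentre: allylic 1,3-strain with the ortho silyloxy group holds the C4 hydrogen in the arene plane, so the tether reaches one face only with the triethylsilyloxy group turned away from the incoming methyl, which places the methyl trans to OSiEt3 ((1R)), the sense known for benzylic alkyl substituents. The step needs addition across C5–C10 and not C5–C6 (the bulky OSi(i-Pr)3 group blocks C6), cyclopropanation and not insertion or aromatic substitution (no C–H bond is placed for five-membered insertion, both donor groups are meta to C10, and the fully substituted C1 cannot rearomatise), and attack on the arene in preference to the C4 oxygen (a hindered, weakly basic silyl ether).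

Step 7
Reactants: 13 (1R,4R)-8a-methylazulenone
Product: 14 (1R,2S,4R)-C2 alcohol (C2 OH trans to the C1 methyl; C4 OSiEt3; C6 OSi(i-Pr)3 trienol ether)
Conditions: (R)-2-methyl-CBS-oxazaborolidine [(R)-1-methyl-3,3-diphenyltetrahydro-1H,3H-pyrrolo[1,2-c][1,3,2]oxazaborole] (20 mol %), catecholborane, toluene, −78 → −40 °C; MeOH, aq. NaHCO3
Reagents that add atoms: none
Why: Corey–Bakshi–Shibata reduction in which the oxazaborolidine binds the ketone with the quaternary C1 as the large group and delivers hydride to the face that carries the C1 methyl, so the (2S) alcohol forms with its oxygen trans to that methyl under reagent control, while catecholborane at low temperature leaves the triene and the silyl ethers alone.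

Step 8
Reactants: 14 (1R,2S,4R)-C2 alcohol
Product: 15 (1R,2S,4R)-C2 tert-butyldimethylsilyl ether (C4 OSiEt3; C6 OSi(i-Pr)3 trienol ether)
Conditions: t-BuMe2SiOTf, 2,6-lutidine, CH2Cl2, −78 → 0 °C
Reagents that add atoms: tert-butyldimethylsilyl triflate, CC(C)(C)[Si](C)(C)OS(=O)(=O)C(F)(F)F
Why: Silyl triflate etherification of the hindered neopentyl-type secondary alcohol gives a tert-butyldimethylsilyl ether that withstands the oxidation, organometallic, buffered fluoride and dissolving-metal steps that follow and later shields one face of the C4 ketone.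

Step 9
Reactants: 15 (1R,2S,4R)-C2 tert-butyldimethylsilyl ether
Product: 16 (1R,2S)-C4 ketone (vinylogous silyl ester: C4=O conjugated with C5=C6–OSi(i-Pr)3; C2 OSiMe2t-Bu)
Conditions: 2,3-dichloro-5,6-dicyano-1,4-benzoquinone (DDQ), CH2Cl2/pH 7 phosphate buffer (10:1), 0 °C
Reagents that add atoms: none
Why: Oxidative deprotection of an allylic silyl ether with DDQ, in which hydride abstraction occurs at C4 because that C–H bond is activated both by its own silyloxy group and, through the C5=C6 bond, by the enol ether oxygen, and water then removes the less hindered triethylsilyl group so that the C4 ketone appears as a vinylogous silyl ester with the non-allylic C2 silyl ether untouched.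

Step 10
Reactants: 16 (1R,2S)-C4 ketone; 17 isopropylmagnesium chloride
Product: 18 (1R,2S,4S)-tertiary carbinol (C4 OH and isopropyl; isopropyl cis to the C1 methyl; C2 OSiMe2t-Bu; C6 OSi(i-Pr)3 trienol ether)
Conditions: anhydrous CeCl3, THF, −78 °C; pH 7 phosphate buffer quench
Reagents that add atoms: none
Why: Organocerium 1,2-addition (Grignard reagent transmetallated with CeCl3) overcomes enolisation, β-hydride reduction and conjugate displacement at the hindered vinylogous ester carbonyl, and the reagent approaches the face that bears the C1 methyl, anti to the bulky C2 silyloxy group and to C10 of the folded seven-membered ring, which sets (4S) with isopropyl cis to the methyl and hydroxyl cis to the C2 oxygen.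

Step 11
Reactants: 18 (1R,2S,4S)-tertiary carbinol
Product: 20 cis-fused β-hydroxy dienone (1R,2S,4S,5S; C6 ketone; C7=C8/C9=C10 diene; H-5 cis to the C1 methyl), via trienol 19 (not isolated)
Conditions: Bu4NF, AcOH (1:1), THF, 0 °C → rt, held until C5 has equilibrated
Reagents that add atoms: none
Why: Fluoride cleaves the silyl enol ether far faster than the hindered alkyl silyl ether, and the liberated trienol ketonises by protonation at C5 (desilylation and keto–enol tautomerism) under an acetate buffer that allows reversible enolisation, so C5 settles in the more stable cis-fused arrangement with C6 anti to the isopropyl and C1-methyl groups, while the buffered medium spares the tertiary aldol from retro-aldol cleavage and dehydration.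

Step 12
Reactants: 20 cis-fused β-hydroxy dienone
Product: 22 cis-fused β,γ-enone (1R,2S,4S,5S; C6 ketone; C8=C9), via lithium dienolate 21 (not isolated)
Conditions: Li, NH3(l)/THF, t-BuOH (1 equiv), −78 °C; rapid quench with solid NH4Cl
Reagents that add atoms: none
Why: Dissolving-metal (Birch-type) 1,6-reduction of a linear dienone, in which two electrons and a proton at the δ-carbon C10 give the C6 dienolate, which shields the carbonyl from further reduction and is protonated kinetically at the α-carbon C7 on rapid ammonium chloride quench, leaving the alkene at C8=C9 out of conjugation and creating no new stereocentre.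

Step 13
Reactants: 22 cis-fused β,γ-enone
Product: 23 (1R,2S,4S,5R,6R)-C4,C6-diol (C2 OSiMe2t-Bu; C8=C9)
Conditions: Me4NBH(OAc)3, MeCN/AcOH (1:1), −25 °C
Reagents that add atoms: none
Why: Evans–Saksena hydroxyl-directed reduction in which the C4 hydroxyl exchanges onto boron and hydride is delivered internally through a six-membered chair-like transition state to the face of the C6 carbonyl on which C4 lies, so the new C6–O bond is cis to H-5 and to the C1 methyl on the seven-membered ring ((6R)), and the cold, weakly acidic medium does not move the β,γ-alkene.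

Step 14
Reactants: 23 (1R,2S,4S,5R,6R)-C4,C6-diol; 24 3,4,5-trimethoxybenzoyl chloride
Product: 25 C6 3,4,5-trimethoxybenzoate (C2 OSiMe2t-Bu; free tertiary C4 OH)
Conditions: 4-(dimethylamino)pyridine, Et3N, CH2Cl2, 0 °C → rt
Reagents that add atoms: none
Why: Acylation under nucleophilic catalysis by 4-(dimethylamino)pyridine (through the N-acylpyridinium ion) takes the only free secondary hydroxyl, since the tertiary C4 hydroxyl is too hindered and C2 is silylated.

Step 15
Reactants: 25 C6 3,4,5-trimethoxybenzoate
Product: 26 C6 3,4,5-trimethoxybenzoate with free C2 and C4 hydroxyls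
Conditions: HF·pyridine, pyridine, THF, 0 °C → rt
Reagents that add atoms: none
Why: Fluoride-driven Si–O cleavage by buffered HF·pyridine removes the secondary silyl ether without ester migration or cleavage and without ionising the tertiary alcohol.

Step 16
Reactants: 26 C6 3,4,5-trimethoxybenzoate with free C2 and C4 hydroxyls; 27 angelic acid
Product: 29 target CNP0112256.1, via angeloyl mixed anhydride 28 (not isolated)
Conditions: 27, 2,4,6-trichlorobenzoyl chloride, Et3N, toluene, rt; then 26, toluene, 75 °C (no acyl-transfer catalyst)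
Reagents that add atoms: none
Why: Yamaguchi-type esterification through the angeloyl 2,4,6-trichlorobenzoyl mixed anhydride acylates the hindered C2 alcohol at the less hindered angeloyl carbonyl, and the absence of a nucleophilic catalyst suppresses the addition–elimination that would isomerise the Z angelate to the E tiglate, the tertiary C4 hydroxyl remaining unacylated.

**Compound list**

1 | 2-hydroxy-4-methylbenzaldehyde | Cc1ccc(C=O)c(O)c1 | starting material
2 | 4-methyl-2-(triisopropylsilyloxy)benzaldehyde | Cc1ccc(C=O)c(O[Si](C(C)C)(C(C)C)C(C)C)c1 | intermediate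
3 | 1-(tert-butyldimethylsilyloxy)-1-methoxyethene | C=C(OC)O[Si](C)(C)C(C)(C)C | starting material
4 | methyl (R)-3-[4-methyl-2-(triisopropylsilyloxy)phenyl]-3-(trichlorosilyloxy)propanoate | COC(=O)C[C@@H](O[Si](Cl)(Cl)Cl)c1ccc(C)cc1O[Si](C(C)C)(C(C)C)C(C)C | intermediate
5 | methyl (R)-3-hydroxy-3-[4-methyl-2-(triisopropylsilyloxy)phenyl]propanoate | COC(=O)C[C@@H](O)c1ccc(C)cc1O[Si](C(C)C)(C(C)C)C(C)C | intermediate
6 | methyl (R)-3-[4-methyl-2-(triisopropylsilyloxy)phenyl]-3-(triethylsilyloxy)propanoate | COC(=O)C[C@@H](O[Si](CC)(CC)CC)c1ccc(C)cc1O[Si](C(C)C)(C(C)C)C(C)C | intermediate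
7 | (R)-3-[4-methyl-2-(triisopropylsilyloxy)phenyl]-3-(triethylsilyloxy)propanoic acid | OC(=O)C[C@@H](O[Si](CC)(CC)CC)c1ccc(C)cc1O[Si](C(C)C)(C(C)C)C(C)C | intermediate
8 | N-ethyl-N-nitrosourea | CCN(N=O)C(N)=O | starting material
9 | isobutyl carbonic mixed anhydride of acid 7 | CC(C)COC(=O)OC(=O)C[C@@H](O[Si](CC)(CC)CC)c1ccc(C)cc1O[Si](C(C)C)(C(C)C)C(C)C | intermediate
10 | diazoethane | CC=[N+]=[N-] | intermediate
11 | (R)-2-diazo-5-[4-methyl-2-(triisopropylsilyloxy)phenyl]-5-(triethylsilyloxy)pentan-3-one | CC(=[N+]=[N-])C(=O)C[C@@H](O[Si](CC)(CC)CC)c1ccc(C)cc1O[Si](C(C)C)(C(C)C)C(C)C | intermediate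
12 | norcaradiene valence isomer of 13 (cyclopropane C1–C5–C10 fused to the cyclopentanone and to the C6=C7–C8=C9 cyclohexadiene; C1 methyl over the diene ring) | O=C1C[C@@H](O[Si](CC)(CC)CC)[C@@]23C(O[Si](C(C)C)(C(C)C)C(C)C)=CC(C)=C[C@@H]2[C@@]13C | intermediate
13 | (3R,8aR)-6,8a-dimethyl-3-(triethylsilyloxy)-4-(triisopropylsilyloxy)-3,8a-dihydroazulen-1(2H)-one (daucane locants 1R,4R; C1 methyl trans to OSiEt3) | O=C1C[C@@H](O[Si](CC)(CC)CC)C2=C(O[Si](C(C)C)(C(C)C)C(C)C)C=C(C)C=C[C@@]12C | intermediate
14 | (1S,3R,8aR)-6,8a-dimethyl-3-(triethylsilyloxy)-4-(triisopropylsilyloxy)-1,2,3,8a-tetrahydroazulen-1-ol (daucane locants 1R,2S,4R; OH trans to the C1 methyl) | O[C@H]1C[C@@H](O[Si](CC)(CC)CC)C2=C(O[Si](C(C)C)(C(C)C)C(C)C)C=C(C)C=C[C@@]12C | intermediate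
15 | C2 tert-butyldimethylsilyl ether of 14 (daucane locants 1R,2S,4R) | CC(C)(C)[Si](C)(C)O[C@H]1C[C@@H](O[Si](CC)(CC)CC)C2=C(O[Si](C(C)C)(C(C)C)C(C)C)C=C(C)C=C[C@@]12C | intermediate
16 | C4 ketone (daucane locants 1R,2S): C2 OSiMe2t-Bu, C4=O, C5=C6 with 6-OSi(i-Pr)3, C7=C8 with 8-methyl, C9=C10, 1-methyl | CC(C)(C)[Si](C)(C)O[C@H]1CC(=O)C2=C(O[Si](C(C)C)(C(C)C)C(C)C)C=C(C)C=C[C@@]12C | intermediate
17 | isopropylmagnesium chloride | CC(C)[Mg]Cl | starting material
18 | tertiary carbinol (daucane locants 1R,2S,4S): as 16 with C4 bearing OH and isopropyl, isopropyl cis to the C1 methyl | CC(C)(C)[Si](C)(C)O[C@H]1C[C@](O)(C(C)C)C2=C(O[Si](C(C)C)(C(C)C)C(C)C)C=C(C)C=C[C@@]12C | intermediate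
19 | trienol (daucane locants 1R,2S,4S): as 18 with free C6 enol OH | CC(C)(C)[Si](C)(C)O[C@H]1C[C@](O)(C(C)C)C2=C(O)C=C(C)C=C[C@@]12C | intermediate
20 | cis-fused β-hydroxy dienone (daucane locants 1R,2S,4S,5S): C6 ketone, C7=C8(CH3)–C9=C10, H-5 cis to the C1 methyl | CC(C)(C)[Si](C)(C)O[C@H]1C[C@](O)(C(C)C)[C@H]2C(=O)C=C(C)C=C[C@@]12C | intermediate
21 | lithium C6 dienolate (O–C6=C7–C8=C9, C10 H2) | [Li+].CC(C)(C)[Si](C)(C)O[C@H]1C[C@](O)(C(C)C)[C@H]2C([O-])=CC(C)=CC[C@@]12C | intermediate
22 | cis-fused β,γ-enone (daucane locants 1R,2S,4S,5S): C6 ketone, C8=C9 | CC(C)(C)[Si](C)(C)O[C@H]1C[C@](O)(C(C)C)[C@H]2C(=O)CC(C)=CC[C@@]12C | intermediate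
23 | (1S,3S,3aR,4R,8aR)-1-(tert-butyldimethylsilyloxy)-6,8a-dimethyl-3-(propan-2-yl)-1,2,3,3a,4,5,8,8a-octahydroazulene-3,4-diol (daucane locants 1R,2S,4S,5R,6R) | CC(C)(C)[Si](C)(C)O[C@H]1C[C@](O)(C(C)C)[C@H]2[C@H](O)CC(C)=CC[C@@]12C | intermediate
24 | 3,4,5-trimethoxybenzoyl chloride | COc1cc(C(=O)Cl)cc(OC)c1OC | starting material
25 | (1S,3S,3aR,4R,8aR)-1-(tert-butyldimethylsilyloxy)-3-hydroxy-6,8a-dimethyl-3-(propan-2-yl)-1,2,3,3a,4,5,8,8a-octahydroazulen-4-yl 3,4,5-trimethoxybenzoate | CC(C)(C)[Si](C)(C)O[C@H]1C[C@](O)(C(C)C)[C@H]2[C@H](OC(=O)c3cc(OC)c(OC)c(OC)c3)CC(C)=CC[C@@]12C | intermediate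
26 | (1S,3S,3aR,4R,8aR)-1,3-dihydroxy-6,8a-dimethyl-3-(propan-2-yl)-1,2,3,3a,4,5,8,8a-octahydroazulen-4-yl 3,4,5-trimethoxybenzoate | O[C@H]1C[C@](O)(C(C)C)[C@H]2[C@H](OC(=O)c3cc(OC)c(OC)c(OC)c3)CC(C)=CC[C@@]12C | intermediate
27 | angelic acid, (Z)-2-methylbut-2-enoic acid | C/C=C(/C)C(=O)O | starting material
28 | (Z)-2-methylbut-2-enoic 2,4,6-trichlorobenzoic anhydride | C/C=C(/C)C(=O)OC(=O)c1c(Cl)cc(Cl)cc1Cl | intermediate
29 | CNP0112256.1, (1S,3S,3aR,4R,8aR)-3-hydroxy-6,8a-dimethyl-3-(propan-2-yl)-4-(3,4,5-trimethoxybenzoyloxy)-1,2,3,3a,4,5,8,8a-octahydroazulen-1-yl (Z)-2-methylbut-2-enoate | C/C=C(/C)C(=O)O[C@H]1C[C@](O)(C(C)C)[C@H]2[C@H](OC(=O)c3cc(OC)c(OC)c(OC)c3)CC(C)=CC[C@@]12C | target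

**Step count and risks**

Total step count: 16. Longest linear sequence: 16 steps (1 to 29); compounds 3, 8, 17, 24 and 27 are bought.

Steps most likely to fail:

Step 6. The carbene may be intercepted by the C4 silyl ether oxygen (five-membered oxonium ylide and silyl transfer) in competition with addition to the arene. The fallback sets out from 5 and comes back at 16; it carries the C4 oxygen as a pivalate, whose acyl-bound oxygen does not engage a carbene, and unmasks it reductively instead of oxidatively. Hydroxy ester 5 is acylated (t-BuCOCl, 4-(dimethylamino)pyridine, pyridine) to pivalate ester F1, and Me3SnOH cleaves only the methyl ester to give acid F2. Activation with i-BuOCOCl/Et3N gives mixed anhydride F3, which acylates diazoethane 10 (from 8) to give diazo ketone F4. Rh2(OAc)4 should then give, through norcaradiene F5, pivalate azulenone F6. CBS reduction as in step 7 gives C2 alcohol F7, i-Bu2AlH (CH2Cl2, −78 °C, aqueous KNaC4H4O6 work-up) removes the pivalate to give diol F8, and MnO2 (CH2Cl2) oxidises only the allylic C4 hydroxyl to hydroxy ketone F9. Silylation with t-BuMe2SiOTf/2,6-lutidine returns to 16.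

Step 9. DDQ may over-oxidise, attacking the electron-rich silyl trienol ether or the C8 methyl group instead of abstracting hydride cleanly at C4. The fallback sets out from 15 and comes back at 16; it separates deprotection from oxidation. HF·pyridine buffered with excess pyridine (THF, 0 °C) removes only the triethylsilyl group to give allylic alcohol F10, which is oxidised at once under neutral conditions with MnO2 (CH2Cl2) to 16.

Step 12. Positional control may be lost in the electron-transfer reduction: protonation of the dienolate at C9 would give the conjugated enone, and over-reduction of the ketone or retro-aldol opening of the tertiary aldol are possible in the basic medium. The fallback sets out from 20 and comes back at 23; it reverses the order of the two reductions and places the alkene by hydrogenation instead of protonation. Me4NBH(OAc)3 (MeCN/AcOH, −25 °C) first gives, by the same hydroxyl-directed delivery, dienyl diol F11. 1,4-Hydrogenation of its s-cis cycloheptadiene with H2 and catalytic Cr(CO)3(naphthalene) (a zerovalent chromium tricarbonyl arene complex; THF, 40 °C) adds hydrogen at C7 and C10 only, leaving the double bond at C8=C9 and giving 23.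

**Further compounds**

F1 | step 6 | methyl (R)-3-[4-methyl-2-(triisopropylsilyloxy)phenyl]-3-(pivaloyloxy)propanoate | COC(=O)C[C@@H](OC(=O)C(C)(C)C)c1ccc(C)cc1O[Si](C(C)C)(C(C)C)C(C)C
F2 | step 6 | (R)-3-[4-methyl-2-(triisopropylsilyloxy)phenyl]-3-(pivaloyloxy)propanoic acid | OC(=O)C[C@@H](OC(=O)C(C)(C)C)c1ccc(C)cc1O[Si](C(C)C)(C(C)C)C(C)C
F3 | step 6 | isobutyl carbonic mixed anhydride of acid F2 | CC(C)COC(=O)OC(=O)C[C@@H](OC(=O)C(C)(C)C)c1ccc(C)cc1O[Si](C(C)C)(C(C)C)C(C)C
F4 | step 6 | (R)-4-diazo-1-[4-methyl-2-(triisopropylsilyloxy)phenyl]-3-oxopentyl pivalate | CC(=[N+]=[N-])C(=O)C[C@@H](OC(=O)C(C)(C)C)c1ccc(C)cc1O[Si](C(C)C)(C(C)C)C(C)C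
F5 | step 6 | norcaradiene valence isomer of F6 (cyclopropane C1–C5–C10) | O=C1C[C@@H](OC(=O)C(C)(C)C)[C@@]23C(O[Si](C(C)C)(C(C)C)C(C)C)=CC(C)=C[C@@H]2[C@@]13C
F6 | step 6 | pivalate azulenone (daucane locants 1R,4R): C2 ketone, C4 pivalate, C6 OSi(i-Pr)3 trienol ether | O=C1C[C@@H](OC(=O)C(C)(C)C)C2=C(O[Si](C(C)C)(C(C)C)C(C)C)C=C(C)C=C[C@@]12C
F7 | step 6 | C2 alcohol (daucane locants 1R,2S,4R): C2 OH, C4 pivalate, C6 OSi(i-Pr)3 trienol ether | O[C@H]1C[C@@H](OC(=O)C(C)(C)C)C2=C(O[Si](C(C)C)(C(C)C)C(C)C)C=C(C)C=C[C@@]12C
F8 | step 6 | C2,C4-diol (daucane locants 1R,2S,4R) with C6 OSi(i-Pr)3 trienol ether | O[C@H]1C[C@@H](O)C2=C(O[Si](C(C)C)(C(C)C)C(C)C)C=C(C)C=C[C@@]12C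
F9 | step 6 | hydroxy ketone (daucane locants 1R,2S): C2 OH, C4 ketone, C6 OSi(i-Pr)3 trienol ether | O[C@H]1CC(=O)C2=C(O[Si](C(C)C)(C(C)C)C(C)C)C=C(C)C=C[C@@]12C
F10 | step 9 | allylic alcohol (daucane locants 1R,2S,4R): C2 OSiMe2t-Bu, C4 OH, C6 OSi(i-Pr)3 trienol ether | CC(C)(C)[Si](C)(C)O[C@H]1C[C@@H](O)C2=C(O[Si](C(C)C)(C(C)C)C(C)C)C=C(C)C=C[C@@]12C
F11 | step 12 | dienyl diol (daucane locants 1R,2S,4S,5R,6R): C2 OSiMe2t-Bu, C4 OH, C6 OH, C7=C8(CH3)–C9=C10 | CC(C)(C)[Si](C)(C)O[C@H]1C[C@](O)(C(C)C)[C@H]2[C@H](O)C=C(C)C=C[C@@]12C
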